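## Retrosynthetic overview

- **Feature.** In ring D the hydroxyl carbon D2 lies between D1 (bonded to C6 of ring A) and D3. Removing D2 and its oxygen as CO leaves the chain D1-D6-D5-D4-D3, with the carboxyl carbon on the central atom D5.
- **Key disconnection.** D1-D2 and D2-D3 are cut, which is a [5+1] cyclocarbonylation of a bis-allylic acetate. In that acetate D1=D6 is the styrene bond on C6, D5 bears OAc and CO2Me, and D4=D3 is a vinyl group.
- **Precursor.** The acetate comes from a beta,gamma-unsaturated alpha-keto ester by vinyl Grignard addition at D5 and acetylation. The keto ester comes from the 6-formylflavone by a Wittig reaction that makes D1=D6. The aldehyde comes from apigenin by O-methylation, C6 iodination under the free 5-OH, and formylation.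
- **Ring order.** Rings A, B and C are bought with apigenin, and ring D is the only ring formed. Saponification and BBr3 demethylation finish the synthesis.

Key step: step 9

Assumption: the target SMILES carries no stereodescriptor, so the C6-D1 biaryl axis is treated as freely rotating. The only stereocentre of the route (D5 in the tertiary alcohol and its acetate) is racemic and vanishes on aromatisation.

## Route

Step 1
Reactants: 1 apigenin
Product: 2 5-hydroxy-7-methoxy-2-(4-methoxyphenyl)chromen-4-one (apigenin 7,4'-dimethyl ether)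
Conditions: MeI (2.2 equiv), K2CO3, DMF, rt
Reagents that add atoms: iodomethane, CI
Why: Williamson ether synthesis: the 7-OH and 4'-OH are free, acidic phenols and are alkylated first, whereas the 5-OH is held in a hydrogen bond to the C4 carbonyl and should stay untouched with two equivalents of MeI and a weak base at room temperature.

Step 2
Reactants: 2 apigenin 7,4'-dimethyl ether
Product: 3 5-hydroxy-6-iodo-7-methoxy-2-(4-methoxyphenyl)chromen-4-one
Conditions: BnMe3N[ICl2] (1.05 equiv), CaCO3, CH2Cl2-MeOH, rt
Reagents that add atoms: benzyltrimethylammonium dichloroiodate, C[N+](C)(C)Cc1ccccc1.Cl[I-]Cl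
Why: Electrophilic aromatic iodination: with the 5-OH free and O7 alkylated, the dichloroiodate reagent is known to attack 5,7-dioxygenated flavones at C6, ortho to the phenol, while ring B is deactivated by the enone and the fully methylated flavone would react at C8 instead, which is why iodination precedes step 3.

Step 3
Reactants: 3 5-hydroxy-6-iodo-7-methoxy-2-(4-methoxyphenyl)chromen-4-one
Product: 4 6-iodo-5,7-dimethoxy-2-(4-methoxyphenyl)chromen-4-one
Conditions: MeI (excess), K2CO3, DMF, 50 °C
Reagents that add atoms: iodomethane, CI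
Why: Williamson ether synthesis under forcing conditions: excess MeI in warm DMF overcomes the chelation of the 5-OH, which is the only acidic site left.

Step 4
Reactants: 4 6-iodo-5,7-dimethoxy-2-(4-methoxyphenyl)chromen-4-one; 5 carbon monoxide
Product: 6 5,7-dimethoxy-2-(4-methoxyphenyl)-4-oxochromene-6-carbaldehyde
Conditions: PdCl2(PPh3)2 (5 mol %), CO (5 atm), HCO2Na (2 equiv), DMF, 100 °C
Reagents that add atoms: carbon monoxide (5), [C-]#[O+]
Why: Palladium-catalysed reductive carbonylation (formylation) of an aryl iodide: oxidative addition, CO insertion, exchange of iodide for formate, loss of CO2 and C-H reductive elimination give the aldehyde, and the sparingly soluble formate supplies hydride slowly enough for CO insertion at the doubly ortho-substituted arylpalladium to come first.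

Step 5
Reactants: 7 methyl bromopyruvate
Product: 9 methyl 2-oxo-3-(triphenyl-lambda5-phosphanylidene)propanoate, via phosphonium bromide 8 (not isolated)
Conditions: PPh3, CH2Cl2, rt; then aq Na2CO3 added to the same flask, rt
Reagents that add atoms: triphenylphosphine, c1ccc(cc1)P(c1ccccc1)c1ccccc1
Why: Standard preparation of a stabilised Wittig ylide: SN2 quaternisation of PPh3 by the alpha-bromo ketone is followed by deprotonation of the strongly acidic acylmethylphosphonium salt, for which aqueous carbonate is enough, so the methyl ester is not hydrolysed.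

Step 6
Reactants: 6 5,7-dimethoxy-2-(4-methoxyphenyl)-4-oxochromene-6-carbaldehyde; 9 methyl 2-oxo-3-(triphenyl-lambda5-phosphanylidene)propanoate
Product: 10 methyl (E)-4-[5,7-dimethoxy-2-(4-methoxyphenyl)-4-oxochromen-6-yl]-2-oxobut-3-enoate
Conditions: 9 (1.2 equiv), PhCO2H (10 mol %), toluene, 100 °C
Reagents that add atoms: none
Why: Wittig olefination with a stabilised acyl ylide, which should give the E-enone D1=D6 under neutral conditions that spare the chromone and avoid the self-condensation that pyruvate esters undergo under aldol conditions.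

Step 7
Reactants: 10 methyl (E)-4-[5,7-dimethoxy-2-(4-methoxyphenyl)-4-oxochromen-6-yl]-2-oxobut-3-enoate; 11 vinylmagnesium bromide
Product: 12 methyl (E)-4-[5,7-dimethoxy-2-(4-methoxyphenyl)-4-oxochromen-6-yl]-2-hydroxy-2-vinylbut-3-enoate (racemic)
Conditions: CH2=CHMgBr (1.1 equiv), THF-CH2Cl2, -78 °C; sat. aq NH4Cl
Reagents that add atoms: vinylmagnesium bromide (11), C=C[Mg]Br
Why: Grignard 1,2-addition: the ketone of the alpha-keto ester is by far the most electrophilic carbonyl present, so one equivalent at -78 °C should leave the vinylogous-ester C4 carbonyl and the methyl ester alone, conjugate addition at D1 is hindered by the two flanking methoxy groups, and the new stereocentre D5 is formed without control as a racemate because it disappears in step 9.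

Step 8
Reactants: 12 methyl (E)-4-[5,7-dimethoxy-2-(4-methoxyphenyl)-4-oxochromen-6-yl]-2-hydroxy-2-vinylbut-3-enoate
Product: 13 methyl (E)-2-acetoxy-4-[5,7-dimethoxy-2-(4-methoxyphenyl)-4-oxochromen-6-yl]-2-vinylbut-3-enoate (racemic)
Conditions: Ac2O (3 equiv), NEt3, 4-(dimethylamino)pyridine (0.2 equiv), CH2Cl2, rt
Reagents that add atoms: acetic anhydride, CC(=O)OC(C)=O
Why: Steglich-type acylation of a tertiary alcohol through the N-acetylpyridinium salt; the basic, non-ionising medium should prevent allylic transposition or loss of water from the bis-allylic carbinol, and the configuration at D5 is not touched.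

Step 9
Reactants: 13 methyl (E)-2-acetoxy-4-[5,7-dimethoxy-2-(4-methoxyphenyl)-4-oxochromen-6-yl]-2-vinylbut-3-enoate; 5 carbon monoxide
Product: 16 methyl 4-acetoxy-3-[5,7-dimethoxy-2-(4-methoxyphenyl)-4-oxochromen-6-yl]benzoate, via dienylketene 14 (not isolated), via free phenol 15 (not isolated)
Conditions: PdCl2(PPh3)2 (5 mol %), CO (60 atm), Ac2O (2 equiv), NEt3 (2 equiv), toluene, 150 °C, autoclave
Reagents that add atoms: carbon monoxide (5), [C-]#[O+]; acetic anhydride, CC(=O)OC(C)=O
Why: Oxidative addition of the bis-allylic C-OAc bond of 13 to zerovalent palladium (formed from PdCl2(PPh3)2 under CO and NEt3) should give a pentadienylpalladium acetate that has no beta-hydrogen to lose; CO inserts at the open terminus D3, and NEt3, acting on the acylpalladium species or on its mixed anhydride with acetate, releases dienylketene 14. Ring D closes by a thermal six-electron electrocyclisation of 14 that joins the ketene carbon D2 to the styrene carbon D1, a proton shift aromatises the ring to phenol 15, and Ac2O traps it as 16. The closest known reaction type is the palladium-catalysed cyclocarbonylation of primary 2,4-pentadienyl acetates to phenyl acetates (5-aryl members give 2-acetoxybiaryls) and of cinnamyl acetates to 1-naphthyl acetates; 13 is a branched, tertiary, ester-bearing member of this family that has not itself been tried, but it should reach the same kind of pentadienylpalladium species, and return of acetate only gives linear isomers that ionise again. The closure needs D3 and D6 cis about D4=D5, which eta-3/eta-1/eta-3 interconversion supplies at little cost, because D5 carries two substituents and one of them (styryl or ester) has to sit anti in any case. Regiochemistry is forgiving: insertion of CO at D3 or at D1 ends in the same arene since D2 becomes bonded to both, insertion at the fully substituted D5 is hindered and reversible, and a naphthol-type closure onto ring A is blocked by the methoxy groups at C5 and C7. No stereocentre is created, and the one at D5 of 13 is erased on ionisation.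

Step 10
Reactants: 16 methyl 4-acetoxy-3-[5,7-dimethoxy-2-(4-methoxyphenyl)-4-oxochromen-6-yl]benzoate
Product: 17 3-[5,7-dimethoxy-2-(4-methoxyphenyl)-4-oxochromen-6-yl]-4-hydroxybenzoic acid
Conditions: LiOH (6 equiv), THF-MeOH-H2O, rt; then 1 M HCl to pH 2
Reagents that add atoms: lithium hydroxide, [Li+].[OH-]
Why: Saponification by acyl-oxygen cleavage: hydroxide removes the aryl acetate at once and the methyl benzoate more slowly, while the fully O-methylated flavone should not open at C2 under aqueous LiOH at room temperature.

Step 11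
Reactants: 17 3-[5,7-dimethoxy-2-(4-methoxyphenyl)-4-oxochromen-6-yl]-4-hydroxybenzoic acid
Product: 18 3-[5,7-dihydroxy-2-(4-hydroxyphenyl)-4-oxochromen-6-yl]-4-hydroxybenzoic acid (CNP0203666.0)
Conditions: BBr3 (12 equiv), CH2Cl2, -78 °C to rt, then 40 °C; ice-water quench (no MeOH, to avoid re-esterification)
Reagents that add atoms: none
Why: Lewis-acid ether cleavage: BBr3 binds each methoxy oxygen and bromide removes the methyl group by SN2; the chelated 5-OMe goes first, the 7- and 4'-OMe need excess reagent and warming, the acid and phenol only consume extra BBr3 and are restored by the water quench, and hot protic acids are avoided because they could move the aryl group from C6 to C8 by Wessely-Moser isomerisation.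

## Compound list

1 | apigenin | O=c1cc(-c2ccc(O)cc2)oc2cc(O)cc(O)c12 | starting material
2 | 5-hydroxy-7-methoxy-2-(4-methoxyphenyl)chromen-4-one | O=c1cc(-c2ccc(OC)cc2)oc2cc(OC)cc(O)c12 | intermediate
3 | 5-hydroxy-6-iodo-7-methoxy-2-(4-methoxyphenyl)chromen-4-one | O=c1cc(-c2ccc(OC)cc2)oc2cc(OC)c(I)c(O)c12 | intermediate
4 | 6-iodo-5,7-dimethoxy-2-(4-methoxyphenyl)chromen-4-one | O=c1cc(-c2ccc(OC)cc2)oc2cc(OC)c(I)c(OC)c12 | intermediate
5 | carbon monoxide | [C-]#[O+] | starting material
6 | 5,7-dimethoxy-2-(4-methoxyphenyl)-4-oxochromene-6-carbaldehyde | O=Cc1c(OC)cc2oc(-c3ccc(OC)cc3)cc(=O)c2c1OC | intermediate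
7 | methyl bromopyruvate | COC(=O)C(=O)CBr | starting material
8 | (3-methoxy-2,3-dioxopropyl)triphenylphosphonium bromide | COC(=O)C(=O)C[P+](c1ccccc1)(c1ccccc1)c1ccccc1.[Br-] | intermediate
9 | methyl 2-oxo-3-(triphenyl-lambda5-phosphanylidene)propanoate | COC(=O)C(=O)C=P(c1ccccc1)(c1ccccc1)c1ccccc1 | intermediate
10 | methyl (E)-4-[5,7-dimethoxy-2-(4-methoxyphenyl)-4-oxochromen-6-yl]-2-oxobut-3-enoate | COC(=O)C(=O)/C=C/c1c(OC)cc2oc(-c3ccc(OC)cc3)cc(=O)c2c1OC | intermediate
11 | vinylmagnesium bromide | C=C[Mg]Br | starting material
12 | methyl (E)-4-[5,7-dimethoxy-2-(4-methoxyphenyl)-4-oxochromen-6-yl]-2-hydroxy-2-vinylbut-3-enoate (racemic) | C=CC(O)(C(=O)OC)/C=C/c1c(OC)cc2oc(-c3ccc(OC)cc3)cc(=O)c2c1OC | intermediate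
13 | methyl (E)-2-acetoxy-4-[5,7-dimethoxy-2-(4-methoxyphenyl)-4-oxochromen-6-yl]-2-vinylbut-3-enoate (racemic) | C=CC(OC(C)=O)(C(=O)OC)/C=C/c1c(OC)cc2oc(-c3ccc(OC)cc3)cc(=O)c2c1OC | intermediate
14 | methyl (2E)-2-{(E)-2-[5,7-dimethoxy-2-(4-methoxyphenyl)-4-oxochromen-6-yl]ethenyl}-5-oxopenta-2,4-dienoate (dienylketene) | O=C=C/C=C(\C=C\c1c(OC)cc2oc(-c3ccc(OC)cc3)cc(=O)c2c1OC)C(=O)OC | intermediate
15 | methyl 3-[5,7-dimethoxy-2-(4-methoxyphenyl)-4-oxochromen-6-yl]-4-hydroxybenzoate | COC(=O)c1ccc(O)c(-c2c(OC)cc3oc(-c4ccc(OC)cc4)cc(=O)c3c2OC)c1 | intermediate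
16 | methyl 4-acetoxy-3-[5,7-dimethoxy-2-(4-methoxyphenyl)-4-oxochromen-6-yl]benzoate | CC(=O)Oc1ccc(C(=O)OC)cc1-c1c(OC)cc2oc(-c3ccc(OC)cc3)cc(=O)c2c1OC | intermediate
17 | 3-[5,7-dimethoxy-2-(4-methoxyphenyl)-4-oxochromen-6-yl]-4-hydroxybenzoic acid | O=C(O)c1ccc(O)c(-c2c(OC)cc3oc(-c4ccc(OC)cc4)cc(=O)c3c2OC)c1 | intermediate
18 | 3-[5,7-dihydroxy-2-(4-hydroxyphenyl)-4-oxochromen-6-yl]-4-hydroxybenzoic acid | O=C(O)c1ccc(O)c(-c2c(O)cc3oc(-c4ccc(O)cc4)cc(=O)c3c2O)c1 | target

## Step count

Total step count: 11.
Longest linear sequence: 10 (steps 1-4 and 6-11). Step 5 is a one-step side branch.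

## Steps most likely to fail

**1. Step 9.**
- What may go wrong: the tertiary, ester-bearing acetate may ionise slowly. The carbonylation may stop at the open-chain dienoyl stage. Acylpalladation at D6 may close a five-membered ring instead. The electron-poor triene may also oligomerise at 150 °C before the hindered D1 is reached.
- Fallback: the C6-D1 biaryl bond is made directly instead of building ring D. It sets out from 4. Suzuki-Miyaura coupling with commercial [2-methoxy-5-(methoxycarbonyl)phenyl]boronic acid (Pd(OAc)2, 2-dicyclohexylphosphino-2',6'-dimethoxybiphenyl, K3PO4, toluene-H2O, 100 °C) should give methyl 3-[5,7-dimethoxy-2-(4-methoxyphenyl)-4-oxochromen-6-yl]-4-methoxybenzoate F1. Saponification with LiOH in THF-MeOH-H2O should give 3-[5,7-dimethoxy-2-(4-methoxyphenyl)-4-oxochromen-6-yl]-4-methoxybenzoic acid F2. Excess BBr3 in CH2Cl2 then cleaves all four methyl ethers, and the fallback comes back to the route at 18.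

**2. Step 7.**
- What may go wrong: chemoselectivity may be lost through conjugate addition to the enone, attack of the hard organomagnesium reagent on the chromone carbonyl or the ester, or poor solubility of the flavone at -78 °C that forces a higher temperature.
- Fallback: D3-D4 is brought in as an alkyne through a soft zinc acetylide and reduced afterwards. It sets out from 10. Trimethylsilylacetylene with Zn(OTf)2 and NEt3 in toluene, a known alkynylation of alpha-keto esters that leaves ordinary carbonyl groups alone, should give methyl (E)-4-[5,7-dimethoxy-2-(4-methoxyphenyl)-4-oxochromen-6-yl]-2-hydroxy-2-[(trimethylsilyl)ethynyl]but-3-enoate F3. Catalytic K2CO3 in MeOH removes the silyl group to give methyl (E)-4-[5,7-dimethoxy-2-(4-methoxyphenyl)-4-oxochromen-6-yl]-2-ethynyl-2-hydroxybut-3-enoate F4. Semi-hydrogenation (H2, Pd/CaCO3 poisoned with Pb(OAc)2, quinoline, EtOAc) turns the terminal alkyne into the vinyl group, and the fallback comes back at 12.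

**3. Step 4.**
- What may go wrong: hydride transfer to the arylpalladium flanked by two methoxy groups may outrun CO insertion, which would cause hydrodeiodination. The aroylpalladium may also be diverted to the carboxylic acid.
- Fallback: the aldehyde carbon is installed as an alkene and uncovered by oxidative cleavage. It sets out from 4. Suzuki-Miyaura vinylation with potassium vinyltrifluoroborate (PdCl2(dppf), Cs2CO3, THF-H2O, 80 °C) should give 6-ethenyl-5,7-dimethoxy-2-(4-methoxyphenyl)chromen-4-one F5. Lemieux-Johnson oxidation (OsO4 cat., NaIO4, 2,6-lutidine, dioxane-H2O) cleaves the electron-rich styrene in preference to the electron-poor C2=C3 bond, and the fallback comes back at 6.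

## Further compounds

F1 | step 9 | methyl 3-[5,7-dimethoxy-2-(4-methoxyphenyl)-4-oxochromen-6-yl]-4-methoxybenzoate | COC(=O)c1ccc(OC)c(-c2c(OC)cc3oc(-c4ccc(OC)cc4)cc(=O)c3c2OC)c1
F2 | step 9 | 3-[5,7-dimethoxy-2-(4-methoxyphenyl)-4-oxochromen-6-yl]-4-methoxybenzoic acid | O=C(O)c1ccc(OC)c(-c2c(OC)cc3oc(-c4ccc(OC)cc4)cc(=O)c3c2OC)c1
F3 | step 7 | methyl (E)-4-[5,7-dimethoxy-2-(4-methoxyphenyl)-4-oxochromen-6-yl]-2-hydroxy-2-[(trimethylsilyl)ethynyl]but-3-enoate (racemic) | C[Si](C)(C)C#CC(O)(C(=O)OC)/C=C/c1c(OC)cc2oc(-c3ccc(OC)cc3)cc(=O)c2c1OC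
F4 | step 7 | methyl (E)-4-[5,7-dimethoxy-2-(4-methoxyphenyl)-4-oxochromen-6-yl]-2-ethynyl-2-hydroxybut-3-enoate (racemic) | C#CC(O)(C(=O)OC)/C=C/c1c(OC)cc2oc(-c3ccc(OC)cc3)cc(=O)c2c1OC
F5 | step 4 | 6-ethenyl-5,7-dimethoxy-2-(4-methoxyphenyl)chromen-4-one | C=Cc1c(OC)cc2oc(-c3ccc(OC)cc3)cc(=O)c2c1OC
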